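**Retrosynthetic overview**
- Target ⇐ buffered fluoride removal of a phenol silyl group ⇐ ketoreductase reduction of the macrocyclic C4 enone (C4 set last, by the enzyme).
- Enone ⇐ oxidation ⇐ intramolecular Nozaki–Hiyama–Kishi closure of the C3–C4 bond. The 11-membered carbocycle is the only ring formed; the arene arrives intact from vanillic acid and is esterified onto C1 before ring closure.
- (E)-2-Iodoalkene ⇐ hydrozirconation–iodination of a 2-butynyl carbinol; C1 ⇐ Noyori transfer hydrogenation of an ynone (first stereocentre).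
- Ynone ⇐ neopentyl aldehyde + propynyl Grignard; (Z)-trisubstituted alkene ⇐ Normant carbocupration of propyne with oxirane opening; quaternary C11 ⇐ isobutyrate alkylation.

Assumption: ring atoms are numbered as in the target name (C1 = ester-bearing carbon, C4 = free carbinol, C11 = gem-dimethyl carbon). The C1 carbinol is S while it bears an alkynyl group and R once that group is an alkenyl group; this is a change of CIP priority only.

**Step 1**
Reactants: 1 ethyl isobutyrate; 2 1,3-dibromopropane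
Product: 4 ethyl 5-bromo-2,2-dimethylpentanoate, via lithium enolate 3 (not isolated)
Conditions: LiN(i-Pr)2, THF, −78 °C; then 2 (3 equiv), −78 °C → rt
Reagents that add atoms: none
Why: Ester enolate alkylation; the fully substituted enolate can react only once and excess dibromide suppresses double displacement, so the quaternary carbon (C11) forms cleanly.

**Step 2**
Reactants: 4 ethyl 5-bromo-2,2-dimethylpentanoate
Product: 5 5-bromo-2,2-dimethylpentan-1-ol
Conditions: i-Bu2AlH (2.5 equiv), CH2Cl2, −78 → 0 °C; aq. potassium sodium tartrate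
Reagents that add atoms: none
Why: Hydride reduction of the ester leaves the primary bromide untouched, and the cold non-basic work-up avoids cyclisation of the bromo alcohol to a tetrahydropyran.

**Step 3**
Reactants: 5 5-bromo-2,2-dimethylpentan-1-ol
Product: 6 [(5-bromo-2,2-dimethylpentyl)oxy](tert-butyl)dimethylsilane
Conditions: TBSCl, imidazole, CH2Cl2, 0 °C → rt
Reagents that add atoms: tert-butyldimethylsilyl chloride, CC(C)(C)[Si](C)(C)Cl
Why: Imidazole-mediated silylation masks the neopentyl alcohol for the organometallic chemistry that follows.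

**Step 4**
Reactants: 6 [(5-bromo-2,2-dimethylpentyl)oxy](tert-butyl)dimethylsilane; 7 propyne; 8 oxirane
Product: 11 (Z)-9-[(tert-butyldimethylsilyl)oxy]-4,8,8-trimethylnon-3-en-1-ol, via Grignard reagent 9 (not isolated), via alkenylcopper 10 (not isolated)
Conditions: Mg, Et2O, reflux; CuBr·SMe2, Et2O/Me2S, −45 °C; 7, −25 °C; then lithium pent-1-ynide, HMPA, 8, −40 °C → rt; aq. NH4Cl
Reagents that add atoms: none
Why: Normant carbocupration; the alkylcopper adds syn across propyne with the alkyl group on the internal carbon, and the alkenylcopper (activated as a mixed alkynyl cuprate) opens oxirane with retention, so the chain and the hydroxyethyl arm end up cis (Z).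

**Step 5**
Reactants: 11 (Z)-9-[(tert-butyldimethylsilyl)oxy]-4,8,8-trimethylnon-3-en-1-ol
Product: 12 (Z)-tert-butyl({9-[(4-methoxybenzyl)oxy]-2,2,6-trimethylnon-6-en-1-yl}oxy)dimethylsilane
Conditions: NaH, PMBCl, Bu4NI (cat.), THF/DMF, 0 °C → rt
Reagents that add atoms: 4-methoxybenzyl chloride, COc1ccc(CCl)cc1
Why: Williamson etherification gives a PMB ether that survives base, hydride, fluoride and organometallics and is later removed oxidatively in the presence of the ester.

**Step 6**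
Reactants: 12 (Z)-tert-butyl({9-[(4-methoxybenzyl)oxy]-2,2,6-trimethylnon-6-en-1-yl}oxy)dimethylsilane
Product: 13 (Z)-9-[(4-methoxybenzyl)oxy]-2,2,6-trimethylnon-6-en-1-ol
Conditions: Bu4NF, THF, rt
Reagents that add atoms: none
Why: Fluoride-driven desilylation frees only the neopentyl alcohol, since the PMB ether and the alkene are inert to fluoride.

**Step 7**
Reactants: 13 (Z)-9-[(4-methoxybenzyl)oxy]-2,2,6-trimethylnon-6-en-1-ol
Product: 14 (Z)-9-[(4-methoxybenzyl)oxy]-2,2,6-trimethylnon-6-enal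
Conditions: Dess–Martin periodinane, NaHCO3, CH2Cl2, rt
Reagents that add atoms: none
Why: Dess–Martin oxidation gives a non-enolisable neopentyl aldehyde without touching the alkene or the PMB ether.

**Step 8**
Reactants: 14 (Z)-9-[(4-methoxybenzyl)oxy]-2,2,6-trimethylnon-6-enal; 15 prop-1-yn-1-ylmagnesium bromide
Product: 16 (9Z)-12-[(4-methoxybenzyl)oxy]-5,5,9-trimethyldodec-9-en-2-yn-4-ol (racemic)
Conditions: THF, 0 °C; aq. NH4Cl
Reagents that add atoms: none
Why: Grignard 1,2-addition of the slim alkynyl nucleophile to the hindered aldehyde installs C2, C3 and the C3 methyl; the racemic carbinol is oxidised in the next step.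

**Step 9**
Reactants: 16 (9Z)-12-[(4-methoxybenzyl)oxy]-5,5,9-trimethyldodec-9-en-2-yn-4-ol (racemic)
Product: 17 (Z)-12-[(4-methoxybenzyl)oxy]-5,5,9-trimethyldodec-9-en-2-yn-4-one
Conditions: Dess–Martin periodinane, NaHCO3, CH2Cl2, rt
Reagents that add atoms: none
Why: Dess–Martin oxidation of the propargylic alcohol gives the achiral, non-enolisable ynone needed for catalytic asymmetric reduction.

**Step 10**
Reactants: 17 (Z)-12-[(4-methoxybenzyl)oxy]-5,5,9-trimethyldodec-9-en-2-yn-4-one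
Product: 18 (4S,9Z)-12-[(4-methoxybenzyl)oxy]-5,5,9-trimethyldodec-9-en-2-yn-4-ol
Conditions: Ru[(S,S)-TsNCH(Ph)CH(Ph)NH](p-cymene) (2 mol%), i-PrOH, rt
Reagents that add atoms: none
Why: Noyori asymmetric transfer hydrogenation; the (S,S)-TsDPEN ruthenium hydride distinguishes the alkynyl from the tert-alkyl flank in its six-membered transition state and gives the S propargylic alcohol, the first stereocentre (C1), without reducing the alkyne or alkene.

**Step 11**
Reactants: 18 (4S,9Z)-12-[(4-methoxybenzyl)oxy]-5,5,9-trimethyldodec-9-en-2-yn-4-ol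
Product: 19 triethyl({(4S,9Z)-12-[(4-methoxybenzyl)oxy]-5,5,9-trimethyldodec-9-en-2-yn-4-yl}oxy)silane
Conditions: TESOTf, 2,6-lutidine, CH2Cl2, −78 → 0 °C
Reagents that add atoms: triethylsilyl trifluoromethanesulfonate, CC[Si](CC)(CC)OS(=O)(=O)C(F)(F)F
Why: The silyl triflate silylates the hindered carbinol, which removes the acidic OH and adds bulk that steers the hydrozirconation away from C2.

**Step 12**
Reactants: 19 triethyl({(4S,9Z)-12-[(4-methoxybenzyl)oxy]-5,5,9-trimethyldodec-9-en-2-yn-4-yl}oxy)silane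
Product: 21 triethyl({(2E,4R,9Z)-2-iodo-12-[(4-methoxybenzyl)oxy]-5,5,9-trimethyldodeca-2,9-dien-4-yl}oxy)silane, via alkenylzirconocene 20 (not isolated)
Conditions: Cp2Zr(H)Cl (2.5 equiv), THF, 50 °C; then I2, 0 °C; aq. Na2S2O3
Reagents that add atoms: iodine, II
Why: Schwartz hydrozirconation adds Zr–H syn and, under equilibrating conditions, puts zirconium on the methyl-bearing alkyne carbon remote from the branched silyloxy carbon; iodinolysis with retention gives the (E)-2-iodoalkene with the methyl cis to C1.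

**Step 13**
Reactants: 21 triethyl({(2E,4R,9Z)-2-iodo-12-[(4-methoxybenzyl)oxy]-5,5,9-trimethyldodeca-2,9-dien-4-yl}oxy)silane
Product: 22 (2E,4R,9Z)-2-iodo-12-[(4-methoxybenzyl)oxy]-5,5,9-trimethyldodeca-2,9-dien-4-ol
Conditions: HF·pyridine, pyridine, THF, 0 °C → rt
Reagents that add atoms: none
Why: Buffered HF cleaves the labile triethylsilyl ether while the PMB ether, the alkenyl iodide and both alkenes are untouched.

**Step 14**
Reactants: 23 vanillic acid
Product: 25 3-methoxy-4-[(triisopropylsilyl)oxy]benzoic acid, via bis-silylated ester 24 (not isolated)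
Conditions: i-Pr3SiCl (2.4 equiv), imidazole, DMF, rt; then AcOH/THF/H2O, rt
Reagents that add atoms: triisopropylsilyl chloride, CC(C)[Si](Cl)(C(C)C)C(C)C
Why: Both acidic groups are silylated and the much more labile silyl ester is then hydrolysed selectively, leaving the phenol protected so the acid cannot oligomerise on activation.

**Step 15**
Reactants: 22 (2E,4R,9Z)-2-iodo-12-[(4-methoxybenzyl)oxy]-5,5,9-trimethyldodeca-2,9-dien-4-ol; 25 3-methoxy-4-[(triisopropylsilyl)oxy]benzoic acid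
Product: 27 (2E,4R,9Z)-2-iodo-12-[(4-methoxybenzyl)oxy]-5,5,9-trimethyldodeca-2,9-dien-4-yl 3-methoxy-4-[(triisopropylsilyl)oxy]benzoate, via mixed anhydride 26 (not isolated)
Conditions: 25, 2,4,6-trichlorobenzoyl chloride, Et3N, THF, rt; then 22, DMAP, toluene, 60 °C
Reagents that add atoms: none
Why: Yamaguchi esterification; DMAP attacks the less hindered aroyl carbonyl of the mixed anhydride and the acylpyridinium acylates the neopentyl-type allylic alcohol without breaking its C–O bond, so C1 keeps its configuration and the ester is in place before C4 exists.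

**Step 16**
Reactants: 27 (2E,4R,9Z)-2-iodo-12-[(4-methoxybenzyl)oxy]-5,5,9-trimethyldodeca-2,9-dien-4-yl 3-methoxy-4-[(triisopropylsilyl)oxy]benzoate
Product: 28 (2E,4R,9Z)-12-hydroxy-2-iodo-5,5,9-trimethyldodeca-2,9-dien-4-yl 3-methoxy-4-[(triisopropylsilyl)oxy]benzoate
Conditions: DDQ, CH2Cl2/pH 7 buffer, 0 °C
Reagents that add atoms: none
Why: Oxidative PMB cleavage by DDQ (hydride abstraction, then hydrolysis of the oxocarbenium ion) frees the primary alcohol without affecting the ester, aryl silyl ether or alkenyl iodide.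

**Step 17**
Reactants: 28 (2E,4R,9Z)-12-hydroxy-2-iodo-5,5,9-trimethyldodeca-2,9-dien-4-yl 3-methoxy-4-[(triisopropylsilyl)oxy]benzoate
Product: 29 (2E,4R,9Z)-2-iodo-5,5,9-trimethyl-12-oxododeca-2,9-dien-4-yl 3-methoxy-4-[(triisopropylsilyl)oxy]benzoate
Conditions: Dess–Martin periodinane, NaHCO3, CH2Cl2, 0 °C → rt; used crude
Reagents that add atoms: none
Why: Buffered Dess–Martin oxidation gives the β,γ-unsaturated aldehyde under neutral conditions, and immediate use prevents migration of the Z alkene into conjugation.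

**Step 18**
Reactants: 29 (2E,4R,9Z)-2-iodo-5,5,9-trimethyl-12-oxododeca-2,9-dien-4-yl 3-methoxy-4-[(triisopropylsilyl)oxy]benzoate
Product: 30 (1R,2E,6Z)-4-hydroxy-3,7,11,11-tetramethylcycloundeca-2,6-dien-1-yl 3-methoxy-4-[(triisopropylsilyl)oxy]benzoate (C4 epimers)
Conditions: CrCl2 (8 equiv), NiCl2 (2 mol%), DMSO/THF, 3 mM, rt
Reagents that add atoms: none
Why: Intramolecular Nozaki–Hiyama–Kishi reaction; zerovalent nickel inserts into the C–I bond, transmetalation gives an alkenyl species of trivalent chromium that adds only to the aldehyde with retention of the E geometry, and high dilution favours the 11-membered ring (the C4 epimer mixture is erased in step 19).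

**Step 19**
Reactants: 30 (1R,2E,6Z)-4-hydroxy-3,7,11,11-tetramethylcycloundeca-2,6-dien-1-yl 3-methoxy-4-[(triisopropylsilyl)oxy]benzoate (C4 epimers)
Product: 31 (1R,2E,6Z)-3,7,11,11-tetramethyl-4-oxocycloundeca-2,6-dien-1-yl 3-methoxy-4-[(triisopropylsilyl)oxy]benzoate
Conditions: Dess–Martin periodinane, NaHCO3, CH2Cl2, 0 °C → rt
Reagents that add atoms: none
Why: Dess–Martin oxidation converges both C4 epimers to one enone under base-free conditions that leave the skipped C6=C7 alkene in place.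

**Step 20**
Reactants: 31 (1R,2E,6Z)-3,7,11,11-tetramethyl-4-oxocycloundeca-2,6-dien-1-yl 3-methoxy-4-[(triisopropylsilyl)oxy]benzoate
Product: 32 (1R,2E,4S,6Z)-4-hydroxy-3,7,11,11-tetramethylcycloundeca-2,6-dien-1-yl 3-methoxy-4-[(triisopropylsilyl)oxy]benzoate
Conditions: ketoreductase (NADPH-dependent, S-selective, picked from a commercial panel), NADP+ (cat.), i-PrOH (10 vol%), phosphate buffer pH 7.0, DMSO (10 vol%), 30 °C
Reagents that add atoms: none
Why: Enzymatic carbonyl reduction by a ketoreductase (alcohol dehydrogenase class); the active site delivers hydride from NADPH to one face of the C4 ketone and sets C4 as S, at neutral pH where neither the ester nor the skipped alkene is at risk, with 2-propanol recycling the cofactor.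

**Step 21**
Reactants: 32 (1R,2E,4S,6Z)-4-hydroxy-3,7,11,11-tetramethylcycloundeca-2,6-dien-1-yl 3-methoxy-4-[(triisopropylsilyl)oxy]benzoate
Product: 33 (1R,2E,4S,6Z)-4-hydroxy-3,7,11,11-tetramethylcycloundeca-2,6-dien-1-yl 4-hydroxy-3-methoxybenzoate
Conditions: Bu4NF, AcOH (1:1), THF, 0 °C
Reagents that add atoms: none
Why: Acetic acid-buffered fluoride cleaves the aryl silyl ether rapidly while the hindered benzoate and the allylic alcohol stay intact, giving the target.

**Compound list**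
1 | ethyl isobutyrate | CCOC(=O)C(C)C | starting material
2 | 1,3-dibromopropane | BrCCCBr | starting material
3 | lithium enolate of ethyl isobutyrate | CCOC(O[Li])=C(C)C | intermediate
4 | ethyl 5-bromo-2,2-dimethylpentanoate | CCOC(=O)C(C)(C)CCCBr | intermediate
5 | 5-bromo-2,2-dimethylpentan-1-ol | OCC(C)(C)CCCBr | intermediate
6 | [(5-bromo-2,2-dimethylpentyl)oxy](tert-butyl)dimethylsilane | CC(C)(C)[Si](C)(C)OCC(C)(C)CCCBr | intermediate
7 | propyne | CC#C | starting material
8 | oxirane (ethylene oxide) | C1CO1 | starting material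
9 | {5-[(tert-butyldimethylsilyl)oxy]-4,4-dimethylpentyl}magnesium bromide | CC(C)(C)[Si](C)(C)OCC(C)(C)CCC[Mg]Br | intermediate
10 | (Z)-{7-[(tert-butyldimethylsilyl)oxy]-2,6,6-trimethylhept-1-en-1-yl}copper | CC(C)(C)[Si](C)(C)OCC(C)(C)CCC/C(C)=C\[Cu] | intermediate
11 | (Z)-9-[(tert-butyldimethylsilyl)oxy]-4,8,8-trimethylnon-3-en-1-ol | OCC/C=C(/C)CCCC(C)(C)CO[Si](C)(C)C(C)(C)C | intermediate
12 | (Z)-tert-butyl({9-[(4-methoxybenzyl)oxy]-2,2,6-trimethylnon-6-en-1-yl}oxy)dimethylsilane | COc1ccc(COCC/C=C(/C)CCCC(C)(C)CO[Si](C)(C)C(C)(C)C)cc1 | intermediate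
13 | (Z)-9-[(4-methoxybenzyl)oxy]-2,2,6-trimethylnon-6-en-1-ol | COc1ccc(COCC/C=C(/C)CCCC(C)(C)CO)cc1 | intermediate
14 | (Z)-9-[(4-methoxybenzyl)oxy]-2,2,6-trimethylnon-6-enal | COc1ccc(COCC/C=C(/C)CCCC(C)(C)C=O)cc1 | intermediate
15 | prop-1-yn-1-ylmagnesium bromide | CC#C[Mg]Br | starting material
16 | (9Z)-12-[(4-methoxybenzyl)oxy]-5,5,9-trimethyldodec-9-en-2-yn-4-ol (racemic) | COc1ccc(COCC/C=C(/C)CCCC(C)(C)C(O)C#CC)cc1 | intermediate
17 | (Z)-12-[(4-methoxybenzyl)oxy]-5,5,9-trimethyldodec-9-en-2-yn-4-one | COc1ccc(COCC/C=C(/C)CCCC(C)(C)C(=O)C#CC)cc1 | intermediate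
18 | (4S,9Z)-12-[(4-methoxybenzyl)oxy]-5,5,9-trimethyldodec-9-en-2-yn-4-ol | CC#C[C@@H](O)C(C)(C)CCC/C(C)=C\CCOCc1ccc(OC)cc1 | intermediate
19 | triethyl({(4S,9Z)-12-[(4-methoxybenzyl)oxy]-5,5,9-trimethyldodec-9-en-2-yn-4-yl}oxy)silane | CC#C[C@@H](O[Si](CC)(CC)CC)C(C)(C)CCC/C(C)=C\CCOCc1ccc(OC)cc1 | intermediate
20 | chlorobis(cyclopentadienyl){(2E,4R,9Z)-12-[(4-methoxybenzyl)oxy]-5,5,9-trimethyl-4-[(triethylsilyl)oxy]dodeca-2,9-dien-2-yl}zirconium | C/C(=C\[C@@H](O[Si](CC)(CC)CC)C(C)(C)CCC/C(C)=C\CCOCc1ccc(OC)cc1)[Zr](Cl)(C1C=CC=C1)C1C=CC=C1 | intermediate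
21 | triethyl({(2E,4R,9Z)-2-iodo-12-[(4-methoxybenzyl)oxy]-5,5,9-trimethyldodeca-2,9-dien-4-yl}oxy)silane | C/C(I)=C\[C@@H](O[Si](CC)(CC)CC)C(C)(C)CCC/C(C)=C\CCOCc1ccc(OC)cc1 | intermediate
22 | (2E,4R,9Z)-2-iodo-12-[(4-methoxybenzyl)oxy]-5,5,9-trimethyldodeca-2,9-dien-4-ol | C/C(I)=C\[C@@H](O)C(C)(C)CCC/C(C)=C\CCOCc1ccc(OC)cc1 | intermediate
23 | vanillic acid (4-hydroxy-3-methoxybenzoic acid) | COc1cc(C(=O)O)ccc1O | starting material
24 | triisopropylsilyl 3-methoxy-4-[(triisopropylsilyl)oxy]benzoate | COc1cc(C(=O)O[Si](C(C)C)(C(C)C)C(C)C)ccc1O[Si](C(C)C)(C(C)C)C(C)C | intermediate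
25 | 3-methoxy-4-[(triisopropylsilyl)oxy]benzoic acid | COc1cc(C(=O)O)ccc1O[Si](C(C)C)(C(C)C)C(C)C | intermediate
26 | 3-methoxy-4-[(triisopropylsilyl)oxy]benzoic 2,4,6-trichlorobenzoic anhydride | COc1cc(C(=O)OC(=O)c2c(Cl)cc(Cl)cc2Cl)ccc1O[Si](C(C)C)(C(C)C)C(C)C | intermediate
27 | (2E,4R,9Z)-2-iodo-12-[(4-methoxybenzyl)oxy]-5,5,9-trimethyldodeca-2,9-dien-4-yl 3-methoxy-4-[(triisopropylsilyl)oxy]benzoate | C/C(I)=C\[C@@H](OC(=O)c1ccc(O[Si](C(C)C)(C(C)C)C(C)C)c(OC)c1)C(C)(C)CCC/C(C)=C\CCOCc1ccc(OC)cc1 | intermediate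
28 | (2E,4R,9Z)-12-hydroxy-2-iodo-5,5,9-trimethyldodeca-2,9-dien-4-yl 3-methoxy-4-[(triisopropylsilyl)oxy]benzoate | C/C(I)=C\[C@@H](OC(=O)c1ccc(O[Si](C(C)C)(C(C)C)C(C)C)c(OC)c1)C(C)(C)CCC/C(C)=C\CCO | intermediate
29 | (2E,4R,9Z)-2-iodo-5,5,9-trimethyl-12-oxododeca-2,9-dien-4-yl 3-methoxy-4-[(triisopropylsilyl)oxy]benzoate | C/C(I)=C\[C@@H](OC(=O)c1ccc(O[Si](C(C)C)(C(C)C)C(C)C)c(OC)c1)C(C)(C)CCC/C(C)=C\CC=O | intermediate
30 | (1R,2E,6Z)-4-hydroxy-3,7,11,11-tetramethylcycloundeca-2,6-dien-1-yl 3-methoxy-4-[(triisopropylsilyl)oxy]benzoate (C4 epimers) | COc1cc(C(=O)O[C@@H]2/C=C(\C)C(O)C/C=C(/C)CCCC2(C)C)ccc1O[Si](C(C)C)(C(C)C)C(C)C | intermediate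
31 | (1R,2E,6Z)-3,7,11,11-tetramethyl-4-oxocycloundeca-2,6-dien-1-yl 3-methoxy-4-[(triisopropylsilyl)oxy]benzoate | COc1cc(C(=O)O[C@@H]2/C=C(\C)C(=O)C/C=C(/C)CCCC2(C)C)ccc1O[Si](C(C)C)(C(C)C)C(C)C | intermediate
32 | (1R,2E,4S,6Z)-4-hydroxy-3,7,11,11-tetramethylcycloundeca-2,6-dien-1-yl 3-methoxy-4-[(triisopropylsilyl)oxy]benzoate | COc1cc(C(=O)O[C@@H]2/C=C(\C)[C@@H](O)C/C=C(/C)CCCC2(C)C)ccc1O[Si](C(C)C)(C(C)C)C(C)C | intermediate
33 | (1R,2E,4S,6Z)-4-hydroxy-3,7,11,11-tetramethylcycloundeca-2,6-dien-1-yl 4-hydroxy-3-methoxybenzoate | COc1cc(C(=O)O[C@@H]2/C=C(\C)[C@@H](O)C/C=C(/C)CCCC2(C)C)ccc1O | target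

**Totals**
Total step count: 21. Longest linear sequence: 20 steps (steps 1–13, then 15–21); step 14 is a one-step side branch.

**Three steps most likely to fail, with fallbacks**

Step 18 (11-membered Nozaki–Hiyama–Kishi closure; ring strain and a fragile β,γ-unsaturated aldehyde). The fallback sets out from 19 and comes back at 31, replacing the alkenyl iodide chemistry by a nickel-catalysed reductive alkyne–aldehyde macrocyclisation in the silyl ether series. DDQ cleavage of the PMB ether of 19 gives (3Z,9S)-4,8,8-trimethyl-9-[(triethylsilyl)oxy]dodec-3-en-10-yn-1-ol F2. Buffered Dess–Martin oxidation gives (3Z,9S)-4,8,8-trimethyl-9-[(triethylsilyl)oxy]dodec-3-en-10-ynal F3. Ni(cod)2 (zerovalent nickel), IMes·HCl, KOt-Bu and Et3SiH in THF at high dilution then join the methyl-bearing alkyne carbon to the aldehyde by oxidative cyclisation and silane cleavage; the cis addition of H and carbon gives the E ring alkene in (1R,2E,6Z)-3,7,11,11-tetramethyl-1,4-bis[(triethylsilyl)oxy]cycloundeca-2,6-diene F4 (C4 epimers). HF·pyridine gives (1R,2E,6Z)-3,7,11,11-tetramethylcycloundeca-2,6-diene-1,4-diol F5 (C4 epimers). MnO2 oxidises the less hindered C4 allylic alcohol to (2E,4R,9Z)-4-hydroxy-2,5,5,9-tetramethylcycloundeca-2,9-dien-1-one F6, and acylation of its C1 hydroxyl with mixed anhydride 26 (DMAP, toluene) gives 31.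

Step 20 (ketoreductase on a bulky macrocyclic enone; a hit with the right facial selectivity is not guaranteed). The fallback sets out from 31 and comes back at 32 by Corey–Bakshi–Shibata reduction: (R)-2-methyl-CBS-oxazaborolidine (20 mol%) and catecholborane in toluene at −40 °C. With the α-methyl alkenyl flank as the large group and the C5 methylene as the small group, this catalyst is predicted to give the 4S alcohol. The fallback makes no new compound (F0).

Step 4 (carbocupration of propyne and oxirane opening; sensitive organocopper chemistry). The fallback sets out from 6 and comes back at 11. Bromide 6 alkylates the dilithium derivative of but-3-yn-1-ol (n-BuLi, THF/HMPA) to give 9-[(tert-butyldimethylsilyl)oxy]-8,8-dimethylnon-3-yn-1-ol F1. Alkoxide-directed iron-catalysed syn-carbomagnesiation (MeMgBr, Fe(acac)3 cat., THF, 0 °C) then puts the methyl group on the remote alkyne carbon and, after protonation, gives 11 with the same Z geometry.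

**Further compounds**
F1 | step 4 | 9-[(tert-butyldimethylsilyl)oxy]-8,8-dimethylnon-3-yn-1-ol | OCCC#CCCCC(C)(C)CO[Si](C)(C)C(C)(C)C
F2 | step 18 | (3Z,9S)-4,8,8-trimethyl-9-[(triethylsilyl)oxy]dodec-3-en-10-yn-1-ol | CC#C[C@@H](O[Si](CC)(CC)CC)C(C)(C)CCC/C(C)=C\CCO
F3 | step 18 | (3Z,9S)-4,8,8-trimethyl-9-[(triethylsilyl)oxy]dodec-3-en-10-ynal | CC#C[C@@H](O[Si](CC)(CC)CC)C(C)(C)CCC/C(C)=C\CC=O
F4 | step 18 | (1R,2E,6Z)-3,7,11,11-tetramethyl-1,4-bis[(triethylsilyl)oxy]cycloundeca-2,6-diene (C4 epimers) | CC[Si](CC)(CC)O[C@@H]1/C=C(\C)C(O[Si](CC)(CC)CC)C/C=C(/C)CCCC1(C)C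
F5 | step 18 | (1R,2E,6Z)-3,7,11,11-tetramethylcycloundeca-2,6-diene-1,4-diol (C4 epimers) | O[C@@H]1/C=C(\C)C(O)C/C=C(/C)CCCC1(C)C
F6 | step 18 | (2E,4R,9Z)-4-hydroxy-2,5,5,9-tetramethylcycloundeca-2,9-dien-1-one | O[C@@H]1/C=C(\C)C(=O)C/C=C(/C)CCCC1(C)C
F0 | step 20 | none | none
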